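**Plan**
- Retrosynthesis: the two aryl–pentyl bonds (at C6 of ring B and C6' of ring A) are cut first, as aryl–alkynyl bonds, back to a depside bis(triflate). Next comes the depside ester C–O bond, then the S–O, O–CH3, O–Si and benzyl ester bonds of two monomers, both traced to 2,4,6-trihydroxybenzoic acid.
- Forward, ring B block: benzyl ester formation, para-silylation, monotriflation and desilylation give 5. Part of 5 is O-methylated and debenzylated to the ring A acid 7.
- Forward, assembly: 7 and 5 are esterified to bis(triflate) 9. One twofold Sonogashira coupling with pent-1-yne attaches both chains, and one hydrogenation saturates them and frees the acid.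
- No ring is formed (both benzene rings are bought in) and the target has no stereocenter.
- Enabling feature: each pentyl chain stands at C6 (ring B) or C6' (ring A), ortho to the carbonyl-bearing carbon C1 or C1'. That is the place of an ortho oxygen of the phloroglucinol carboxylate, where a triflate is activated for oxidative addition.

Key step: step 8

Remark: ring A is the 4-methoxy acyl ring (primed locants) and ring B the ring that carries the carboxyl group; acid 1 is sold as a hydrate and is taken as dried material.

Step 1
Reactants: 1 2,4,6-trihydroxybenzoic acid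
Product: 2 benzyl 2,4,6-trihydroxybenzoate
Conditions: BnBr (1.0 equiv), KHCO3 (1.1 equiv), DMF, rt
Reagents that add atoms: benzyl bromide, BrCc1ccccc1
Why: Carboxylate O-alkylation (SN2 esterification): bicarbonate deprotonates only the strongly acidic carboxyl group, so the carboxylate is benzylated while the three phenols and the ring carbons should stay untouched at room temperature, where the acid does not yet decarboxylate.

Step 2
Reactants: 2 benzyl 2,4,6-trihydroxybenzoate
Product: 3 benzyl 2,6-dihydroxy-4-{[tri(propan-2-yl)silyl]oxy}benzoate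
Conditions: TIPSCl (1.05 equiv), imidazole, DMF, 0 °C
Reagents that add atoms: chlorotri(propan-2-yl)silane, CC(C)[Si](Cl)(C(C)C)C(C)C
Why: Regioselective silyl ether formation: the 4-OH is the most acidic and the only unhindered phenol, whereas both ortho hydroxyls are hydrogen-bonded to the ester and flanked by it, so the bulky silyl chloride should take the para oxygen alone.

Step 3
Reactants: 3 benzyl 2,6-dihydroxy-4-{[tri(propan-2-yl)silyl]oxy}benzoate
Product: 4 benzyl 2-hydroxy-6-(trifluoromethanesulfonyloxy)-4-{[tri(propan-2-yl)silyl]oxy}benzoate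
Conditions: Tf2O (1.05 equiv), pyridine, CH2Cl2, −20 to 0 °C
Reagents that add atoms: trifluoromethanesulfonic anhydride, O=S(=O)(OS(=O)(=O)C(F)(F)F)C(F)(F)F
Why: O-Sulfonylation of a phenol (triflation) that limits itself to one site: the two ortho hydroxyls are equivalent, and once one is triflated the other is locked in a hydrogen bond to the ester carbonyl on a ring deactivated by the sulfonate, as in the known monotriflation of 2,6-dihydroxyaryl ketones and esters.

Step 4
Reactants: 4 benzyl 2-hydroxy-6-(trifluoromethanesulfonyloxy)-4-{[tri(propan-2-yl)silyl]oxy}benzoate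
Product: 5 benzyl 2,4-dihydroxy-6-(trifluoromethanesulfonyloxy)benzoate
Conditions: TBAF, AcOH, THF, 0 °C
Reagents that add atoms: none
Why: Fluoride-induced cleavage of an aryl silyl ether, buffered by acetic acid so that the aryl triflate and the benzyl ester are not exposed to free phenoxide or basic fluoride.

Step 5
Reactants: 5 benzyl 2,4-dihydroxy-6-(trifluoromethanesulfonyloxy)benzoate (the portion destined for ring A)
Product: 6 benzyl 2-hydroxy-4-methoxy-6-(trifluoromethanesulfonyloxy)benzoate
Conditions: MeOH, PPh3, DIAD, THF, 0 °C to rt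
Reagents that add atoms: methanol, CO
Why: Mitsunobu etherification: under neutral conditions the acidic free 4-OH is methylated while the chelated 2-OH does not react, and the aryl triflate is inert to the phosphine and the azodicarboxylate.

Step 6
Reactants: 6 benzyl 2-hydroxy-4-methoxy-6-(trifluoromethanesulfonyloxy)benzoate
Product: 7 2-hydroxy-4-methoxy-6-(trifluoromethanesulfonyloxy)benzoic acid
Conditions: H2 (1 atm), Pd/C, EtOAc, rt
Reagents that add atoms: none
Why: Catalytic hydrogenolysis of a benzyl ester, which is fast at 1 atm in a neutral solvent, whereas reductive cleavage of an aryl triflate over Pd/C needs an added amine base and should therefore not compete.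

Step 7
Reactants: 7 2-hydroxy-4-methoxy-6-(trifluoromethanesulfonyloxy)benzoic acid; 5 benzyl 2,4-dihydroxy-6-(trifluoromethanesulfonyloxy)benzoate
Product: 9 benzyl 2-hydroxy-4-{[2-hydroxy-4-methoxy-6-(trifluoromethanesulfonyloxy)benzoyl]oxy}-6-(trifluoromethanesulfonyloxy)benzoate, via the aroyl trifluoroacetate mixed anhydride 8 (not isolated)
Conditions: TFAA, toluene, 0 °C to rt
Reagents that add atoms: none
Why: Mixed-anhydride esterification (trifluoroacetic anhydride method for hindered depside esters): the 2,6-disubstituted acid is activated as its aroyl trifluoroacetate and acylates the free 4-OH of 5, since the 2-OH of each partner is chelated to its own carbonyl group and too hindered to react.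

Step 8
Reactants: 9 benzyl 2-hydroxy-4-{[2-hydroxy-4-methoxy-6-(trifluoromethanesulfonyloxy)benzoyl]oxy}-6-(trifluoromethanesulfonyloxy)benzoate; 10 pent-1-yne (4 equiv)
Product: 11 benzyl 2-hydroxy-4-{[2-hydroxy-4-methoxy-6-(pent-1-yn-1-yl)benzoyl]oxy}-6-(pent-1-yn-1-yl)benzoate
Conditions: PdCl2(PPh3)2 (10 mol %), CuI (20 mol %), iPr2NEt (4 equiv), degassed DMF, 50 °C, sealed tube
Reagents that add atoms: none
Why: Sonogashira coupling at two sites: PdCl2(PPh3)2 is reduced in the flask to zerovalent palladium, which inserts into each aryl C–OTf bond (both activated by the ortho carbonyl group, the benzyl ester at C1 of ring B and the depside ester at C1' of ring A), while CuI and the amine turn pent-1-yne into the copper acetylide that transmetalates to the arylpalladium triflate, and reductive elimination forms the C6–C(sp) and C6'–C(sp) bonds. The closest known reaction is the Sonogashira coupling of salicylate-type aryl triflates ortho to an ester carbonyl, run here twice on one substrate. No ring is closed and no stereocenter is formed. The step needs oxidative addition at both C–OTf bonds without attack on the aryl ester of the depside or on the sulfonate sulfur; a hindered tertiary amine serves as a non-nucleophilic base, the chelated phenols are too weakly nucleophilic to transacylate, and the two triflates are comparably activated so that neither site should lag. The phenols lie meta to the new alkynes and both carboxyl groups are esterified, so neither benzofuran nor isocoumarin formation can follow the coupling.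

Step 9
Reactants: 11 benzyl 2-hydroxy-4-{[2-hydroxy-4-methoxy-6-(pent-1-yn-1-yl)benzoyl]oxy}-6-(pent-1-yn-1-yl)benzoate
Product: 12 perlatolic acid, 2-hydroxy-4-[(2-hydroxy-4-methoxy-6-pentylbenzoyl)oxy]-6-pentylbenzoic acid
Conditions: H2 (1 atm), Pd/C, EtOAc, rt
Reagents that add atoms: none
Why: Heterogeneous catalytic hydrogenation combined with benzyl ester hydrogenolysis: both alkynes are saturated to pentyl chains and the benzyl group leaves as toluene, while the aryl ester of the depside, the methyl ether and the phenols are inert to H2 over Pd/C.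

**Compound list**
1 | 2,4,6-trihydroxybenzoic acid | O=C(O)c1c(O)cc(O)cc1O | starting material
2 | benzyl 2,4,6-trihydroxybenzoate | O=C(OCc1ccccc1)c1c(O)cc(O)cc1O | intermediate
3 | benzyl 2,6-dihydroxy-4-{[tri(propan-2-yl)silyl]oxy}benzoate | CC(C)[Si](Oc1cc(O)c(C(=O)OCc2ccccc2)c(O)c1)(C(C)C)C(C)C | intermediate
4 | benzyl 2-hydroxy-6-(trifluoromethanesulfonyloxy)-4-{[tri(propan-2-yl)silyl]oxy}benzoate | CC(C)[Si](Oc1cc(O)c(C(=O)OCc2ccccc2)c(OS(=O)(=O)C(F)(F)F)c1)(C(C)C)C(C)C | intermediate
5 | benzyl 2,4-dihydroxy-6-(trifluoromethanesulfonyloxy)benzoate | O=C(OCc1ccccc1)c1c(O)cc(O)cc1OS(=O)(=O)C(F)(F)F | intermediate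
6 | benzyl 2-hydroxy-4-methoxy-6-(trifluoromethanesulfonyloxy)benzoate | COc1cc(O)c(C(=O)OCc2ccccc2)c(OS(=O)(=O)C(F)(F)F)c1 | intermediate
7 | 2-hydroxy-4-methoxy-6-(trifluoromethanesulfonyloxy)benzoic acid | COc1cc(O)c(C(=O)O)c(OS(=O)(=O)C(F)(F)F)c1 | intermediate
8 | 2-hydroxy-4-methoxy-6-(trifluoromethanesulfonyloxy)benzoic trifluoroacetic anhydride (mixed anhydride of 7, not isolated) | COc1cc(O)c(C(=O)OC(=O)C(F)(F)F)c(OS(=O)(=O)C(F)(F)F)c1 | intermediate
9 | benzyl 2-hydroxy-4-{[2-hydroxy-4-methoxy-6-(trifluoromethanesulfonyloxy)benzoyl]oxy}-6-(trifluoromethanesulfonyloxy)benzoate | O=C(OCc1ccccc1)c1c(O)cc(OC(=O)c2c(O)cc(OC)cc2OS(=O)(=O)C(F)(F)F)cc1OS(=O)(=O)C(F)(F)F | intermediate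
10 | pent-1-yne | CCCC#C | starting material
11 | benzyl 2-hydroxy-4-{[2-hydroxy-4-methoxy-6-(pent-1-yn-1-yl)benzoyl]oxy}-6-(pent-1-yn-1-yl)benzoate | CCCC#Cc1cc(OC(=O)c2c(O)cc(OC)cc2C#CCCC)cc(O)c1C(=O)OCc1ccccc1 | intermediate
12 | perlatolic acid, 2-hydroxy-4-[(2-hydroxy-4-methoxy-6-pentylbenzoyl)oxy]-6-pentylbenzoic acid | CCCCCc1cc(OC(=O)c2c(O)cc(OC)cc2CCCCC)cc(O)c1C(=O)O | target

**Step count**
Total: 9 steps. Longest linear sequence: 9 steps (1 to 12 through 6 and 7; block 5 enters a second time in step 7).

**Steps most likely to fail**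

Step 8. The second coupling may stall once one triflate has reacted. Prolonged contact with amine and copper acetylide may also transacylate the depside ester or strip a triflate by attack at sulfur. The fallback forms the aryl–alkynyl bonds on the monomers and esterifies afterwards. It sets out from 5 and 6. Each is coupled with 10 under the conditions of step 8, which should give benzyl 2,4-dihydroxy-6-(pent-1-yn-1-yl)benzoate F1 and benzyl 2-hydroxy-4-methoxy-6-(pent-1-yn-1-yl)benzoate F2. Hydrogenation of F2 over Pd/C should saturate the alkyne and cleave the benzyl ester to 2-hydroxy-4-methoxy-6-pentylbenzoic acid F3. Esterification of F3 with the free 4-OH of F1 (TFAA, toluene) should give benzyl 2-hydroxy-4-[(2-hydroxy-4-methoxy-6-pentylbenzoyl)oxy]-6-(pent-1-yn-1-yl)benzoate F4. Hydrogenation of F4 over Pd/C comes back to the route at 12.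

Step 7. Acylation of the electron-poor 4-OH of 5 may be slow, the phenol may be trifluoroacetylated instead, or the hydroxy acid may condense with itself. The fallback esterifies before ring B carries its triflate. It sets out from 2 and 7. The unhindered, more nucleophilic 4-OH of 2 is acylated by 7 (TFAA, toluene), which should give benzyl 2,6-dihydroxy-4-{[2-hydroxy-4-methoxy-6-(trifluoromethanesulfonyloxy)benzoyl]oxy}benzoate F5. Monotriflation of one of the two equivalent ring B hydroxyls (Tf2O 1.0 equiv, pyridine, CH2Cl2, −20 °C) should then limit itself to one site for the reason given in step 3. It comes back to the route at 9.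

Step 6. The carbonyl-activated C–OTf bond may be cleaved reductively during debenzylation. The fallback carries the ring A carboxyl group as an acid-labile ester, so that no hydrogenation is run beside the triflate. It sets out from 1. Alkylation with 4-methoxybenzyl chloride and KHCO3 in DMF should give (4-methoxyphenyl)methyl 2,4,6-trihydroxybenzoate F6. Mitsunobu methylation of the para hydroxyl (MeOH, PPh3, DIAD) should give (4-methoxyphenyl)methyl 2,6-dihydroxy-4-methoxybenzoate F7. Monotriflation as in step 3 should give (4-methoxyphenyl)methyl 2-hydroxy-4-methoxy-6-(trifluoromethanesulfonyloxy)benzoate F8. TFA with anisole in CH2Cl2 at 0 °C then removes the ester and comes back to the route at 7.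

**Further compounds**
F1 | step 8 | benzyl 2,4-dihydroxy-6-(pent-1-yn-1-yl)benzoate | CCCC#Cc1cc(O)cc(O)c1C(=O)OCc1ccccc1
F2 | step 8 | benzyl 2-hydroxy-4-methoxy-6-(pent-1-yn-1-yl)benzoate | CCCC#Cc1cc(OC)cc(O)c1C(=O)OCc1ccccc1
F3 | step 8 | 2-hydroxy-4-methoxy-6-pentylbenzoic acid | CCCCCc1cc(OC)cc(O)c1C(=O)O
F4 | step 8 | benzyl 2-hydroxy-4-[(2-hydroxy-4-methoxy-6-pentylbenzoyl)oxy]-6-(pent-1-yn-1-yl)benzoate | CCCC#Cc1cc(OC(=O)c2c(O)cc(OC)cc2CCCCC)cc(O)c1C(=O)OCc1ccccc1
F5 | step 7 | benzyl 2,6-dihydroxy-4-{[2-hydroxy-4-methoxy-6-(trifluoromethanesulfonyloxy)benzoyl]oxy}benzoate | O=C(OCc1ccccc1)c1c(O)cc(OC(=O)c2c(O)cc(OC)cc2OS(=O)(=O)C(F)(F)F)cc1O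
F6 | step 6 | (4-methoxyphenyl)methyl 2,4,6-trihydroxybenzoate | COc1ccc(COC(=O)c2c(O)cc(O)cc2O)cc1
F7 | step 6 | (4-methoxyphenyl)methyl 2,6-dihydroxy-4-methoxybenzoate | COc1ccc(COC(=O)c2c(O)cc(OC)cc2O)cc1
F8 | step 6 | (4-methoxyphenyl)methyl 2-hydroxy-4-methoxy-6-(trifluoromethanesulfonyloxy)benzoate | COc1ccc(COC(=O)c2c(O)cc(OC)cc2OS(=O)(=O)C(F)(F)F)cc1
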